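**Plan**
1. Retrosynthesis: the O5–H and O4′–H bonds are traced back to a methyl and a benzyl ether. The pyranone is then cut at O1–C8a and C4–C4a into 3,4,5,6-tetramethoxybenzyne and the enolate of an α-methoxy β-keto ester. The keto ester is cut at C2–C3 into an aroyl chloride and methyl methoxyacetate.
2. Enabling feature: once O5 is a methyl ether, ring A (C4a, C5–C8, C8a) carries four identical methoxy groups. The aryne C4a≡C8a then has a mirror plane, so O1 and C4 can add to either carbon and still give one flavone.
3. Forward: ring A is brought in complete as an o-silylaryl triflate (three steps). Ring B with C2 comes from the acid chloride, and C3/C4 from the ester (one step). Ring C, the only ring formed, closes in the aryne step, and one Lewis-acid deprotection ends the route.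
4. Stereochemistry: the target has no stereocentre and no stereoaxis. The only stereocentre on the way, the α-carbon of the keto ester, is racemic and disappears on enolisation.

Key step: step 5

Remark: calycopterin is achiral, so the single constitution drawn is the whole target and no stereocontrolled step is needed; 1,2,3,4-tetramethoxybenzene is taken as a catalogue compound.

**Step 1**
Reactants: 1 1,2,3,4-tetramethoxybenzene
Product: 4 2,3,4,5-tetramethoxyphenol, via aryllithium 2 (not isolated), via lithium aryltrimethoxyborate 3 (not isolated)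
Conditions: n-BuLi (1.1 equiv), TMEDA, THF, 0 °C; B(OMe)3, −78 °C → rt; AcOH, 30% H2O2, 0 °C → rt
Reagents that add atoms: hydrogen peroxide, OO
Why: Directed ortho-metalation beside a terminal methoxy group (the two open ring positions are equivalent), borate formation and oxidative boron-to-oxygen aryl shift (hydroxydeboronation) should give the phenol in one flask.

**Step 2**
Reactants: 4 2,3,4,5-tetramethoxyphenol
Product: 5 2-bromo-3,4,5,6-tetramethoxyphenol
Conditions: NBS (1.0 equiv), CH2Cl2, −20 → 0 °C, dark, anhydrous
Reagents that add atoms: N-bromosuccinimide, O=C1CCC(=O)N1Br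
Why: Electrophilic aromatic bromination can only occur at the single unsubstituted carbon, which is ortho to the hydroxyl; low temperature and exclusion of water are meant to hold back oxidation of the electron-rich ring.

**Step 3**
Reactants: 5 2-bromo-3,4,5,6-tetramethoxyphenol
Product: 9 2,3,4,5-tetramethoxy-6-(trimethylsilyl)phenyl trifluoromethanesulfonate, via aryl trimethylsilyl ether 6 (not isolated), via 2-silyloxyaryllithium 7 (not isolated), via lithium 2-silylphenolate 8 (not isolated)
Conditions: HMDS, THF, 70 °C, then evaporate; n-BuLi, THF, −78 °C; Tf2O, −78 °C → rt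
Reagents that add atoms: hexamethyldisilazane, C[Si](C)(C)N[Si](C)(C)C; trifluoromethanesulfonic anhydride, O=S(=O)(OS(=O)(=O)C(F)(F)F)C(F)(F)F
Why: O-Silylation, bromine–lithium exchange and anionic 1,3 O→C silyl shift (retro-Brook rearrangement) put the silyl group ortho to a phenolate that is trapped by triflic anhydride, the standard way from an o-bromophenol to a Kobayashi aryne precursor.

**Step 4**
Reactants: 10 methyl methoxyacetate; 11 4-(benzyloxy)benzoyl chloride
Product: 13 methyl 3-[4-(benzyloxy)phenyl]-2-methoxy-3-oxopropanoate (racemic), via lithium ester enolate 12 (not isolated)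
Conditions: LDA (2.1 equiv), 10 (2.1 equiv), THF, −78 °C; 11 (1.0 equiv) added slowly, −78 → −40 °C; aq. NH4Cl
Reagents that add atoms: none
Why: Crossed Claisen C-acylation of an ester enolate by a non-enolisable aroyl chloride, in which the second equivalent of enolate deprotonates the more acidic β-keto ester as it forms and so prevents a second acylation.

**Step 5**
Reactants: 9 2,3,4,5-tetramethoxy-6-(trimethylsilyl)phenyl trifluoromethanesulfonate; 13 methyl 3-[4-(benzyloxy)phenyl]-2-methoxy-3-oxopropanoate
Product: 17 2-[4-(benzyloxy)phenyl]-3,5,6,7,8-pentamethoxy-4H-chromen-4-one, via cesium keto ester enolate 14 (not isolated), via 3,4,5,6-tetramethoxybenzyne 15 (not isolated), via O-arylated aryl anion 16 (not isolated)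
Conditions: CsF (4 equiv), THF, 65 °C; 9 (1.5 equiv) added over 6 h
Reagents that add atoms: none
Why: Proposed new method: fluoride removes the silyl group of 9 and triflate leaves to give aryne 15, while CsF (and then the methoxide released in each turnover) turns 13 into the chelated cesium enolate 14; the enolate oxygen adds to one aryne carbon (O1–C8a) to give aryl anion 16, which attacks the cis-placed ester carbonyl (C4–C4a) and expels methoxide. The pyranone ring thus closes by a 6-exo-trig addition–elimination of an aryl carbanion on an ester, and no stereocentre is formed. The closest known reaction types are the CsF-mediated aryne annulation of salicylate esters to xanthones (the same O-arylation and acyl capture, with a phenoxide in place of the enolate) and the aryne acyl-alkylation of β-keto esters (the same partners, but reacting through carbon). The step needs O- over C-arylation of the ambident enolate: the enolate carbon is fully substituted (OMe, CO2Me, aroyl) and each aryne carbon is flanked by a methoxy group, so C-attack would have to build a quaternary carbon next to an ortho substituent, whereas the oxygen end is unhindered and carries most of the charge in the loosely paired cesium salt. Regiochemistry does not arise because 15 has a mirror plane bisecting the C4a–C8a and C6–C7 bonds, and the E-enolate (O⁻ and CO2Me cis, favoured by Cs⁺ chelation and by the aryl/ester clash in the other isomer) is the geometry that can close. THF is chosen because it has no acidic C–H to protonate 16 before acyl capture, and slow addition of 9 keeps the aryne concentration low.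

**Step 6**
Reactants: 17 2-[4-(benzyloxy)phenyl]-3,5,6,7,8-pentamethoxy-4H-chromen-4-one
Product: 18 calycopterin, 5-hydroxy-2-(4-hydroxyphenyl)-3,6,7,8-tetramethoxy-4H-chromen-4-one
Conditions: BCl3 (5 equiv), pentamethylbenzene (3 equiv), CH2Cl2, −78 → 0 °C; then MeOH, aq. HCl
Reagents that add atoms: none
Why: Lewis-acid ether cleavage in which BCl3 held in a six-membered chelate between the C4 carbonyl and O5 removes only the peri methyl group, while the aryl benzyl ether is cleaved at low temperature with pentamethylbenzene as benzyl-cation scavenger; the 3-, 6-, 7- and 8-methoxy groups lack an equally good chelate and should remain.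

**Compound list**
1 | 1,2,3,4-tetramethoxybenzene | COc1ccc(OC)c(OC)c1OC | starting material
2 | (2,3,4,5-tetramethoxyphenyl)lithium (in situ) | [Li]c1cc(OC)c(OC)c(OC)c1OC | intermediate
3 | lithium trimethoxy(2,3,4,5-tetramethoxyphenyl)borate (in situ) | CO[B-](OC)(OC)c1cc(OC)c(OC)c(OC)c1OC.[Li+] | intermediate
4 | 2,3,4,5-tetramethoxyphenol | Oc1cc(OC)c(OC)c(OC)c1OC | intermediate
5 | 2-bromo-3,4,5,6-tetramethoxyphenol | Oc1c(Br)c(OC)c(OC)c(OC)c1OC | intermediate
6 | (2-bromo-3,4,5,6-tetramethoxyphenoxy)trimethylsilane (in situ) | C[Si](C)(C)Oc1c(Br)c(OC)c(OC)c(OC)c1OC | intermediate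
7 | [2,3,4,5-tetramethoxy-6-(trimethylsilyloxy)phenyl]lithium (in situ) | C[Si](C)(C)Oc1c([Li])c(OC)c(OC)c(OC)c1OC | intermediate
8 | lithium 2,3,4,5-tetramethoxy-6-(trimethylsilyl)phenolate (in situ) | [Li+].[O-]c1c([Si](C)(C)C)c(OC)c(OC)c(OC)c1OC | intermediate
9 | 2,3,4,5-tetramethoxy-6-(trimethylsilyl)phenyl trifluoromethanesulfonate | COc1c(OC)c(OC)c(OS(=O)(=O)C(F)(F)F)c([Si](C)(C)C)c1OC | intermediate
10 | methyl methoxyacetate | COCC(=O)OC | starting material
11 | 4-(benzyloxy)benzoyl chloride | O=C(Cl)c1ccc(OCc2ccccc2)cc1 | starting material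
12 | lithium 1,2-dimethoxyethen-1-olate (in situ) | [Li+].[O-]C(OC)=COC | intermediate
13 | methyl 3-[4-(benzyloxy)phenyl]-2-methoxy-3-oxopropanoate (racemic, enolisable α-carbon) | COC(=O)C(OC)C(=O)c1ccc(OCc2ccccc2)cc1 | intermediate
14 | cesium (1E)-1-[4-(benzyloxy)phenyl]-2,3-dimethoxy-3-oxoprop-1-en-1-olate (in situ) | COC(=O)/C(OC)=C(\[O-])c1ccc(OCc2ccccc2)cc1.[Cs+] | intermediate
15 | 3,4,5,6-tetramethoxybenzyne (in situ) | COC1=C(OC)C(OC)=C(OC)C#C1 | intermediate
16 | cesium 2-{[(1E)-1-[4-(benzyloxy)phenyl]-2,3-dimethoxy-3-oxoprop-1-en-1-yl]oxy}-3,4,5,6-tetramethoxybenzen-1-ide (in situ) | COC(=O)/C(OC)=C(\Oc1[c-]c(OC)c(OC)c(OC)c1OC)c1ccc(OCc2ccccc2)cc1.[Cs+] | intermediate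
17 | 2-[4-(benzyloxy)phenyl]-3,5,6,7,8-pentamethoxy-4H-chromen-4-one | COc1c(OC)c(OC)c2c(=O)c(OC)c(-c3ccc(OCc4ccccc4)cc3)oc2c1OC | intermediate
18 | calycopterin, 5-hydroxy-2-(4-hydroxyphenyl)-3,6,7,8-tetramethoxy-4H-chromen-4-one (achiral) | COc1c(OC)c(O)c2c(=O)c(OC)c(-c3ccc(O)cc3)oc2c1OC | target

**Step count**
Total: 6 steps. Longest linear sequence: 5 steps (1, 2, 3, 5, 6, from compound 1); the keto ester branch joins after one step (4).

**Steps most likely to fail**

Step 5 (proposed new method). The enolate may attack the aryne through carbon, after which the aryl anion adds to the ketone and the C–C bond is cleaved (acyl-alkylation). Alternatively the aryl anion may be protonated before it reaches the ester. The fallback is a Baker–Venkataraman flavone synthesis, all known chemistry, that sets out from phenol 4 and acid chloride 11 and rejoins the route at 17. Friedel–Crafts acylation of 4 at its only free ring carbon with methoxyacetic acid in BF3·OEt2 (80 °C) should give 1-(2-hydroxy-3,4,5,6-tetramethoxyphenyl)-2-methoxyethan-1-one F1. O-Aroylation with 11 (Et3N, DMAP, CH2Cl2) should give 2-(methoxyacetyl)-3,4,5,6-tetramethoxyphenyl 4-(benzyloxy)benzoate F2. LiHMDS in THF (−78 °C → rt) should shift the aroyl group from oxygen to carbon to give 1-[4-(benzyloxy)phenyl]-3-(2-hydroxy-3,4,5,6-tetramethoxyphenyl)-2-methoxypropane-1,3-dione F3. Cyclodehydration (TsOH, toluene, 80 °C) then gives 17. Steps 2 to 4 are not needed on this path.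

Step 6. Ether cleavage may continue past O5 to the neighbouring 6-methoxy (or the 3-methoxy) group through the boron chelate, or the freed benzyl cation may alkylate the phenolic ring. The fallback separates the two deprotections, setting out from 17 and returning at 18. Hydrogenolysis (H2, Pd/C, EtOAc–MeOH, rt) should give 2-(4-hydroxyphenyl)-3,5,6,7,8-pentamethoxy-4H-chromen-4-one F4. The milder chelating acid AlCl3 in MeCN (rt) should then remove only the peri methyl group to give 18.

Step 2. The N-bromo reagent may oxidise the p-alkoxyphenol ring with loss of a methyl group (quinone formation) instead of substituting it. The fallback installs the silyl group by carbamate-directed ortho-metalation, without a bromide, setting out from 4 and returning at 9 (steps 2 and 3 are bypassed). Isopropyl isocyanate with Et3N in CH2Cl2 should give 2,3,4,5-tetramethoxyphenyl N-isopropylcarbamate F5. In situ N-silylation (TBSOTf, TMEDA), n-BuLi at −78 °C, TMSCl and aqueous work-up should give 2,3,4,5-tetramethoxy-6-(trimethylsilyl)phenyl N-isopropylcarbamate F6. Et2NH with DBU in MeCN (40 °C) should free 2,3,4,5-tetramethoxy-6-(trimethylsilyl)phenol F7, and triflation with PhNTf2 in the same flask gives 9.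

**Further compounds**
F1 | step 5 | 1-(2-hydroxy-3,4,5,6-tetramethoxyphenyl)-2-methoxyethan-1-one | COCC(=O)c1c(O)c(OC)c(OC)c(OC)c1OC
F2 | step 5 | 2-(methoxyacetyl)-3,4,5,6-tetramethoxyphenyl 4-(benzyloxy)benzoate | COCC(=O)c1c(OC(=O)c2ccc(OCc3ccccc3)cc2)c(OC)c(OC)c(OC)c1OC
F3 | step 5 | 1-[4-(benzyloxy)phenyl]-3-(2-hydroxy-3,4,5,6-tetramethoxyphenyl)-2-methoxypropane-1,3-dione | COC(C(=O)c1ccc(OCc2ccccc2)cc1)C(=O)c1c(O)c(OC)c(OC)c(OC)c1OC
F4 | step 6 | 2-(4-hydroxyphenyl)-3,5,6,7,8-pentamethoxy-4H-chromen-4-one | COc1c(OC)c(OC)c2c(=O)c(OC)c(-c3ccc(O)cc3)oc2c1OC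
F5 | step 2 | 2,3,4,5-tetramethoxyphenyl N-isopropylcarbamate | CC(C)NC(=O)Oc1cc(OC)c(OC)c(OC)c1OC
F6 | step 2 | 2,3,4,5-tetramethoxy-6-(trimethylsilyl)phenyl N-isopropylcarbamate | CC(C)NC(=O)Oc1c([Si](C)(C)C)c(OC)c(OC)c(OC)c1OC
F7 | step 2 | 2,3,4,5-tetramethoxy-6-(trimethylsilyl)phenol | Oc1c([Si](C)(C)C)c(OC)c(OC)c(OC)c1OC
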